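The synthesis rests on the bond between C1 of ring B (the resorcinol carbon meta to both O3–H and O5–Me and para to the C4 methylene bridge) and the benzylic CH2 of its guaiacylethyl arm. C1 is out of reach of electrophilic substitution and ortho-lithiation. In the arm-free three-ring precursor 13, however, it carries the only aromatic C–H without an ortho neighbour. A one-pot iridium C–H borylation/Suzuki–Miyaura alkenylation therefore turns that bare C–H directly into the C–C bond and joins 13 to bromostyrene 15. 4-Methylbenzyl ethers, which offer no unhindered C–H, guard the phenols. A single hydrogenation then saturates the stilbene and frees every phenol.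

Key step: step 10

Remark on the chemistry: rings are labelled A (guaiacyl ring of the arm on ring B), B (ring whose OH and OMe flank the bridge; C1 arm, C3 OH, C4 bridge, C5 OMe), C (second resorcinol ring) and D (its guaiacyl ring); the target is achiral, and 1, 5, 9 and 14 are taken as purchasable.

Step 1
Reactants: 1 5-bromoresorcinol
Product: 2 2-bromo-4,6-dihydroxybenzaldehyde
Conditions: POCl3, DMF, MeCN, 0 °C to rt; then H2O, 50 °C
Reagents that add atoms: N,N-dimethylformamide, CN(C)C=O (formyl carbon); water, O (aldehyde oxygen)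
Why: Vilsmeier–Haack formylation, in which the chloroiminium ion should attack the position ortho to one OH and para to the other (two equivalent sites) rather than the carbon squeezed between both OH groups, as with orcinol, and hydrolysis of the iminium salt frees the aldehyde.

Step 2
Reactants: 2 2-bromo-4,6-dihydroxybenzaldehyde
Product: 3 2-bromo-6-hydroxy-4-(4-methylbenzyloxy)benzaldehyde
Conditions: 4-MeC6H4CH2Br (1 equiv), CsHCO3, MeCN, 60 °C
Reagents that add atoms: 4-methylbenzyl bromide, Cc1ccc(CBr)cc1
Why: Williamson ether synthesis in which the 6-OH is held in a hydrogen bond to the aldehyde and is less acidic, so the weak base should ionise and alkylate only the 4-OH, which fixes the oxygen of ring C that ends as free phenol.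

Step 3
Reactants: 3 2-bromo-6-hydroxy-4-(4-methylbenzyloxy)benzaldehyde
Product: 4 2-bromo-6-methoxy-4-(4-methylbenzyloxy)benzaldehyde
Conditions: MeI, K2CO3, DMF, rt
Reagents that add atoms: iodomethane, CI
Why: Williamson O-methylation of the remaining chelated phenol with the stronger base places the ring C methoxy group ortho to the future bridge carbon.

Step 4
Reactants: 5 2-methoxy-4-vinylphenol
Product: 6 2-methoxy-1-(4-methylbenzyloxy)-4-vinylbenzene
Conditions: 4-MeC6H4CH2Br, K2CO3, DMF, rt (trace BHT)
Reagents that add atoms: 4-methylbenzyl bromide, Cc1ccc(CBr)cc1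
Why: Williamson ether synthesis on the only phenol, with mild base and room temperature sparing the styrene.

Step 5
Reactants: 6 2-methoxy-1-(4-methylbenzyloxy)-4-vinylbenzene; 4 2-bromo-6-methoxy-4-(4-methylbenzyloxy)benzaldehyde
Product: 8 2-methoxy-6-{2-[3-methoxy-4-(4-methylbenzyloxy)phenyl]ethyl}-4-(4-methylbenzyloxy)benzaldehyde (ring C–D aldehyde), via B-alkyl-9-BBN 7 (not isolated)
Conditions: 6, 9-BBN-H, THF, 0 °C to rt; then aq K3PO4, 4, Pd(dppf)Cl2 (cat.), THF/DMF, 55 °C
Reagents that add atoms: 9-borabicyclo[3.3.1]nonane, [H]B1C2CCCC1CCC2 (its boryl group stands in 7 only; 8 keeps one hydrogen of it)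
Why: Hydroboration with 9-BBN places boron on the terminal styrene carbon and the B-alkyl Suzuki–Miyaura coupling then replaces the bromide activated by the ortho aldehyde, while adding the aqueous base to the borane before 4 should keep the borane from reducing the aldehyde.

Step 6
Reactants: 9 3-methoxyphenol
Product: 10 1-methoxy-3-(methoxymethoxy)benzene
Conditions: MOMCl, iPr2NEt, CH2Cl2, 0 °C to rt
Reagents that add atoms: chloromethyl methyl ether, COCCl
Why: O-alkylation of the phenol gives the MOM acetal that serves as directing group in the next step.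

Step 7
Reactants: 10 1-methoxy-3-(methoxymethoxy)benzene; 8 ring C–D aldehyde
Product: 12 racemic [2-methoxy-6-(methoxymethoxy)phenyl]{2-methoxy-6-[2-(3-methoxy-4-(4-methylbenzyloxy)phenyl)ethyl]-4-(4-methylbenzyloxy)phenyl}methanol, via aryllithium 11 (not isolated)
Conditions: 10 (slight excess), n-BuLi, THF, 0 °C to rt; then 8, −78 to 0 °C; aq NH4Cl
Reagents that add atoms: n-butyllithium, [Li]CCCC (lithium stands in 11 only)
Why: Directed ortho-metalation, in which OMe and OMOM cooperate so that n-BuLi removes only the proton between them and the aryllithium adds 1,2 to the non-enolisable aldehyde, gives the carbinol centre as a racemate that step 8 erases.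

Step 8
Reactants: 12 racemic diaryl carbinol
Product: 13 3-methoxy-2-{2-methoxy-6-[2-(3-methoxy-4-(4-methylbenzyloxy)phenyl)ethyl]-4-(4-methylbenzyloxy)benzyl}phenol
Conditions: Et3SiH (excess), CF3CO2H, CH2Cl2, −10 to 0 °C
Reagents that add atoms: none
Why: Ionic hydrogenation: the acid ionises the doubly benzylic alcohol, whose cation is stabilised by four ortho/para oxygen substituents, and opens the MOM acetal next to it, the excess silane should reduce both carbocations faster than they can attack an arene, and the aryl 4-methylbenzyl and methyl ethers should outlast the short, cold acid contact.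

Step 9
Reactants: 14 (E)-4-benzyloxy-3-methoxycinnamic acid
Product: 15 (E)-1-benzyloxy-4-(2-bromovinyl)-2-methoxybenzene
Conditions: NBS, LiOAc (cat.), MeCN/H2O, rt
Reagents that add atoms: N-bromosuccinimide, O=C1CCC(=O)N1Br
Why: Catalytic Hunsdiecker-type bromodecarboxylation, in which bromonium transfer from NBS to the electron-rich cinnamate double bond is followed by anti loss of CO2, should give the E-bromoalkene and outrun bromination of the dialkoxyarene ring.

Step 10
Reactants: 13 arm-free diarylmethane phenol; 15 (E)-1-benzyloxy-4-(2-bromovinyl)-2-methoxybenzene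
Product: 18 5-[(E)-2-(4-benzyloxy-3-methoxyphenyl)vinyl]-3-methoxy-2-{2-methoxy-6-[2-(3-methoxy-4-(4-methylbenzyloxy)phenyl)ethyl]-4-(4-methylbenzyloxy)benzyl}phenol, via O-boryl ether 16 (not isolated), via bis-boryl arene 17 (not isolated)
Conditions: HBpin (1.2 equiv), THF, rt; [Ir(OMe)(cod)]2 (cat.), dtbpy (cat.), B2pin2 (1 equiv), THF, 70 °C; evaporate; then 15, Pd(dppf)Cl2 (cat.), aq K3PO4, 1,4-dioxane, 70 °C
Reagents that add atoms: pinacolborane, [H]B1OC(C)(C)C(C)(C)O1, and bis(pinacolato)diboron, CC1(C)OB(OC1(C)C)B1OC(C)(C)C(C)(C)O1 (their boryl groups stand in 16 and 17 only; 18 keeps none of their atoms)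
Why: Pinacolborane first caps the ring B phenol as O-boryl ether 16; the dtbpy-ligated iridium tris(boryl) complex then cleaves an aromatic C–H bond by oxidative addition and releases boronate 17, and because this crowded catalyst avoids any C–H next to a substituent it should take only C1–H of ring B, the one C–H among sixteen with hydrogen on both sides (both ring C C–H bonds lie between two substituents, and every C–H of ring D and of the two p-xylyl-type protecting groups has an ortho neighbour). After the solvent swap Pd(0) inserts into the C–Br bond of 15 with retention, the base-activated boronate hands over the ring B aryl group, reductive elimination forms the C1–CH= bond, and the aqueous base hydrolyses the O–B bond back to the phenol. The closest known reaction type is the one-pot iridium C–H borylation/Suzuki–Miyaura sequence of 1,2,3-trisubstituted arenes, including phenols masked in the flask as O-Bpin. No ring is closed and no stereocentre is formed; the E geometry of 15 is carried over but is of no consequence because step 11 saturates the alkene. The step needs site selectivity only, which is secured by the 1,2,3-substitution pattern of ring B and by the use of 4-methylbenzyl instead of benzyl ethers, and boron meta to both oxygens should also make 17 slow to protodeboronate.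

Step 11
Reactants: 18 protected stilbene
Product: 19 target CNP0079000.0
Conditions: H2 (1–3 bar), Pd/C, EtOAc/MeOH, rt
Reagents that add atoms: none
Why: Heterogeneous catalytic hydrogenation should saturate the stilbene C=C and hydrogenolyse the three benzylic C–O bonds in one operation, while the diarylmethane and bibenzyl C–C bonds and the aryl methyl ethers are inert.

Compound list
1 | 5-bromoresorcinol | Oc1cc(O)cc(Br)c1 | starting material
2 | 2-bromo-4,6-dihydroxybenzaldehyde | O=Cc1c(Br)cc(O)cc1O | intermediate
3 | 2-bromo-6-hydroxy-4-(4-methylbenzyloxy)benzaldehyde | O=Cc1c(Br)cc(OCc2ccc(C)cc2)cc1O | intermediate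
4 | 2-bromo-6-methoxy-4-(4-methylbenzyloxy)benzaldehyde | O=Cc1c(Br)cc(OCc2ccc(C)cc2)cc1OC | intermediate
5 | 2-methoxy-4-vinylphenol | C=Cc1ccc(O)c(OC)c1 | starting material
6 | 2-methoxy-1-(4-methylbenzyloxy)-4-vinylbenzene | C=Cc1ccc(OCc2ccc(C)cc2)c(OC)c1 | intermediate
7 | 9-{2-[3-methoxy-4-(4-methylbenzyloxy)phenyl]ethyl}-9-borabicyclo[3.3.1]nonane (not isolated) | COc1cc(CCB2C3CCCC2CCC3)ccc1OCc1ccc(C)cc1 | intermediate
8 | 2-methoxy-6-{2-[3-methoxy-4-(4-methylbenzyloxy)phenyl]ethyl}-4-(4-methylbenzyloxy)benzaldehyde | O=Cc1c(CCc2ccc(OCc3ccc(C)cc3)c(OC)c2)cc(OCc2ccc(C)cc2)cc1OC | intermediate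
9 | 3-methoxyphenol | COc1cccc(O)c1 | starting material
10 | 1-methoxy-3-(methoxymethoxy)benzene | COCOc1cccc(OC)c1 | intermediate
11 | 2-methoxy-6-(methoxymethoxy)phenyllithium (not isolated) | [Li]c1c(OC)cccc1OCOC | intermediate
12 | racemic diaryl carbinol from 11 and 8 | OC(c1c(OC)cccc1OCOC)c1c(CCc2ccc(OCc3ccc(C)cc3)c(OC)c2)cc(OCc2ccc(C)cc2)cc1OC | intermediate
13 | 3-methoxy-2-{2-methoxy-6-[2-(3-methoxy-4-(4-methylbenzyloxy)phenyl)ethyl]-4-(4-methylbenzyloxy)benzyl}phenol | Oc1cccc(OC)c1Cc1c(CCc2ccc(OCc3ccc(C)cc3)c(OC)c2)cc(OCc2ccc(C)cc2)cc1OC | intermediate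
14 | (E)-4-benzyloxy-3-methoxycinnamic acid | OC(=O)/C=C/c1ccc(OCc2ccccc2)c(OC)c1 | starting material
15 | (E)-1-benzyloxy-4-(2-bromovinyl)-2-methoxybenzene | Br/C=C/c1ccc(OCc2ccccc2)c(OC)c1 | intermediate
16 | O-(pinacolatoboryl) ether of 13 (not isolated) | CC1(C)OB(Oc2cccc(OC)c2Cc2c(CCc3ccc(OCc4ccc(C)cc4)c(OC)c3)cc(OCc3ccc(C)cc3)cc2OC)OC1(C)C | intermediate
17 | O-boryl ether of 13 with Bpin at C1 of ring B (not isolated) | CC1(C)OB(Oc2cc(B3OC(C)(C)C(C)(C)O3)cc(OC)c2Cc2c(CCc3ccc(OCc4ccc(C)cc4)c(OC)c3)cc(OCc3ccc(C)cc3)cc2OC)OC1(C)C | intermediate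
18 | 5-[(E)-2-(4-benzyloxy-3-methoxyphenyl)vinyl]-3-methoxy-2-{2-methoxy-6-[2-(3-methoxy-4-(4-methylbenzyloxy)phenyl)ethyl]-4-(4-methylbenzyloxy)benzyl}phenol | COc1cc(/C=C/c2cc(O)c(Cc3c(CCc4ccc(OCc5ccc(C)cc5)c(OC)c4)cc(OCc4ccc(C)cc4)cc3OC)c(OC)c2)ccc1OCc1ccccc1 | intermediate
19 | CNP0079000.0, methylene-bridged bis(bibenzyl) | COc1cc(CCc2cc(O)c(Cc3c(CCc4ccc(O)c(OC)c4)cc(O)cc3OC)c(OC)c2)ccc1O | target

Total step count: 11. Longest linear sequence: 8 steps (1, 2, 3, 5, 7, 8, 10, 11).

Steps most likely to fail

Step 10. The borylation may stall on the crowded, Lewis-basic substrate. It may also spread to C–H bonds next to oxygen on rings B or D, and iridium and boron residues may slow the palladium stage while the bromostyrene degrades.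
- The fallback sets out from 8, brings the coupling handle in with ring B, and reverses the polarity of the union.
- 3-Chloro-5-methoxyphenol F1 (purchased) is converted with MOMCl/iPr2NEt into 1-chloro-3-methoxy-5-(methoxymethoxy)benzene F2.
- n-BuLi in THF at low temperature, under coordination control by the two oxygen groups, gives 4-chloro-2-methoxy-6-(methoxymethoxy)phenyllithium F3.
- F3 adds to 8 to give chloro carbinol F4.
- Et3SiH/CF3CO2H then gives the 5-chloro analogue of 13 F5.
- B-alkyl Suzuki–Miyaura coupling of the aryl chloride with borane 7 (Pd(OAc)2/SPhos, K3PO4, toluene/H2O) forms the same C1–CH2 bond at the saturated level and gives tris(4-methylbenzyl) ether F6.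
- Hydrogenolysis (H2, Pd/C) of F6 comes back to the route at 19.

Step 8. Several processes could compete:
- The long-lived benzylic cation may close a seven-membered ring onto ring D.
- The released methoxymethyl cation may alkylate an electron-rich ring.
- A 4-methylbenzyl ether may be lost, or the carbinol may fragment in acid.

The fallback sets out from 8 and never passes through a carbinol, because ring B is carried as a cyclohexane-1,3-dione and aromatised afterwards.
- Three-component reductive alkylation of 8 with cyclohexane-1,3-dione and Hantzsch ester (L-proline cat., CH2Cl2, rt; Knoevenagel condensation/transfer hydrogenation) gives 2-(arylmethyl)cyclohexane-1,3-dione F7.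
- HC(OMe)3/MeOH/TsOH gives the single possible methyl enol ether, 3-methoxy-2-(arylmethyl)cyclohex-2-enone F8.
- Dehydrogenation (LDA, then N-tert-butylbenzenesulfinimidoyl chloride, THF, −78 °C) with tautomerisation comes back to the route at 13.

Step 5. β-Hydride transfer from the 2-arylethylborane to the aldehyde, or β-hydride elimination on palladium, may consume both partners. The fallback sets out from 4 and 6.
- A Heck reaction (Pd(OAc)2, P(o-tol)3, Et3N, DMF, 100 °C) gives (E)-stilbene aldehyde F9.
- Diimide reduction (dipotassium azodicarboxylate, AcOH, THF/MeOH) saturates the alkene without touching the aldehyde or the benzylic ethers and comes back to the route at 8.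

Further compounds
F1 | step 10 | 3-chloro-5-methoxyphenol (purchased) | COc1cc(O)cc(Cl)c1
F2 | step 10 | 1-chloro-3-methoxy-5-(methoxymethoxy)benzene | COCOc1cc(Cl)cc(OC)c1
F3 | step 10 | 4-chloro-2-methoxy-6-(methoxymethoxy)phenyllithium | [Li]c1c(OC)cc(Cl)cc1OCOC
F4 | step 10 | racemic chloro carbinol from F3 and 8 | OC(c1c(OC)cc(Cl)cc1OCOC)c1c(CCc2ccc(OCc3ccc(C)cc3)c(OC)c2)cc(OCc2ccc(C)cc2)cc1OC
F5 | step 10 | 5-chloro analogue of 13 | Oc1cc(Cl)cc(OC)c1Cc1c(CCc2ccc(OCc3ccc(C)cc3)c(OC)c2)cc(OCc2ccc(C)cc2)cc1OC
F6 | step 10 | tris(4-methylbenzyl) ether of the target | Oc1cc(CCc2ccc(OCc3ccc(C)cc3)c(OC)c2)cc(OC)c1Cc1c(CCc2ccc(OCc3ccc(C)cc3)c(OC)c2)cc(OCc2ccc(C)cc2)cc1OC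
F7 | step 8 | 2-(arylmethyl)cyclohexane-1,3-dione from 8 | O=C1CCCC(=O)C1Cc1c(CCc2ccc(OCc3ccc(C)cc3)c(OC)c2)cc(OCc2ccc(C)cc2)cc1OC
F8 | step 8 | 3-methoxy-2-(arylmethyl)cyclohex-2-enone | COC1=C(Cc2c(CCc3ccc(OCc4ccc(C)cc4)c(OC)c3)cc(OCc3ccc(C)cc3)cc2OC)C(=O)CCC1
F9 | step 5 | (E)-stilbene aldehyde from 4 and 6 | O=Cc1c(/C=C/c2ccc(OCc3ccc(C)cc3)c(OC)c2)cc(OCc2ccc(C)cc2)cc1OC
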